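**Retrosynthetic overview**
1. Drimane numbering is used (ring A = C1–C5 and C10, ring B = C5–C10, C11 = OCH2 on C9, C12 = CH2 on C8). The last bonds made are the C11–O aryl ether (Mitsunobu with umbelliferone), the 3α-OH (from the C3 ketone), the C1–C2 single bond (CuH), and both C4 methyls together with C8=C12 (one exhaustive methylation/Hofmann step).
2. Key disconnection: ring A is opened at C1–C2 and C4–C5, so C2–C3–C4 becomes an acetone unit (from 2-methoxypropene) that is stitched onto a ring B allylic alcohol by Claisen rearrangement and aldol condensation in one flask.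
3. Enabling feature: the C6=C7 double bond of ring B is γ,δ to the C3 oxygen (C3–C4–C5–C6=C7 is a Claisen retron). A β-oxygen on C7 can therefore deliver the acetone CH2 to C5 and leave as that alkene, while C1 sits on quaternary C10 as a non-enolisable aldehyde that only the ketone methyl can reach.
4. Ring B comes from a catalytic enantioselective Diels–Alder reaction of an (E)-2-methyl enal with a 2-silyloxydiene (sets C9 and C10), followed by Saegusa oxidation, Mannich reaction (C12) and Luche reduction (C7–OH).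
5. Order of ring formation: ring B (step 3), ring A (step 8); the coumarin is attached last (step 13).

Key step: step 8

Assumption 1: β is the face of the C10 methyl group and α the opposite face; these and the drimane atom numbers are used for every intermediate.
Assumption 2: the step 3 catalyst antipode is taken to be the (R)-prolinol-derived oxazaborolidinium, on the accepted formyl C–H···O binding model for 2-substituted enals; the mirror-image catalyst is the alternative if the sense is opposite.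

Step 1
Reactants: 1 2-(tert-butyldiphenylsilyloxy)acetaldehyde; 2 2-(triphenylphosphoranylidene)propanal
Product: 3 (E)-4-(tert-butyldiphenylsilyloxy)-2-methylbut-2-enal
Conditions: toluene, 80 °C
Reagents that add atoms: none
Why: Wittig olefination with a formyl-stabilised ylide, which reacts with the more electrophilic saturated aldehyde and should give the E-trisubstituted enal.

Step 2
Reactants: 4 but-3-en-2-one
Product: 5 2-(triisopropylsilyloxy)buta-1,3-diene
Conditions: i-Pr3SiOTf, Et3N, Et2O, 0 °C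
Reagents that add atoms: triisopropylsilyl trifluoromethanesulfonate CC(C)[Si](OS(=O)(=O)C(F)(F)F)(C(C)C)C(C)C
Why: Soft enolisation and O-silylation of the methyl ketone, the standard entry to 2-silyloxydienes.

Step 3
Reactants: 3 (E)-4-(tert-butyldiphenylsilyloxy)-2-methylbut-2-enal; 5 2-(triisopropylsilyloxy)buta-1,3-diene
Product: 6 (1S,6S)-6-[(tert-butyldiphenylsilyloxy)methyl]-1-methyl-4-(triisopropylsilyloxy)cyclohex-3-ene-1-carbaldehyde
Conditions: (R)-3,3-diphenyl-1-(2-methylphenyl)tetrahydro-1H,3H-pyrrolo[1,2-c][1,3,2]oxazaborole·HNTf2 (20 mol%), CH2Cl2, −78 → −20 °C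
Reagents that add atoms: none
Why: Enantioselective Diels–Alder reaction under cationic oxazaborolidine catalysis; the nucleophilic CH2 terminus of the diene bonds to the enal β-carbon (C9), suprafacial addition to the E-enal places the C10 methyl and the C9 CH2OSi arm cis, and the catalyst shields one face of the bound enal so that C9 and C10 are set absolutely.

Step 4
Reactants: 6 (1S,6S)-6-[(tert-butyldiphenylsilyloxy)methyl]-1-methyl-4-(triisopropylsilyloxy)cyclohex-3-ene-1-carbaldehyde
Product: 7 (1S,6S)-6-[(tert-butyldiphenylsilyloxy)methyl]-1-methyl-4-oxocyclohex-2-ene-1-carbaldehyde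
Conditions: Pd(OAc)2 (1.1 equiv), MeCN, 40 °C
Reagents that add atoms: none
Why: Saegusa–Ito oxidation; palladation of the silyl enol ether at C6 and β-hydride loss from C5 (the only β-hydrogens) should give the C5=C6 enone regiospecifically under neutral conditions that spare the aldehyde.

Step 5
Reactants: 7 (1S,6S)-6-[(tert-butyldiphenylsilyloxy)methyl]-1-methyl-4-oxocyclohex-2-ene-1-carbaldehyde
Product: 8 (4S,5S)-5-[(tert-butyldiphenylsilyloxy)methyl]-4-(dimethoxymethyl)-4-methylcyclohex-2-en-1-one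
Conditions: HC(OMe)3, MeOH, pyridinium p-toluenesulfonate (5 mol%), 0 °C → rt
Reagents that add atoms: trimethyl orthoformate COC(OC)OC
Why: Acid-catalysed acetalisation; the aldehyde reacts much faster than the conjugated ketone, and acidic conditions avoid the base-induced deformylation to which this γ-formyl enone is prone.

Step 6
Reactants: 8 (4S,5S)-5-[(tert-butyldiphenylsilyloxy)methyl]-4-(dimethoxymethyl)-4-methylcyclohex-2-en-1-one
Product: 10 (4S,5S,6R)-5-[(tert-butyldiphenylsilyloxy)methyl]-4-(dimethoxymethyl)-6-[(dimethylamino)methyl]-4-methylcyclohex-2-en-1-one, via lithium dienolate 9 (not isolated)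
Conditions: LiN(i-Pr)2, THF, −78 °C; then Me2N=CH2 I, −78 → 0 °C
Reagents that add atoms: N,N-dimethylmethyleneiminium iodide C=[N+](C)C.[I-]
Why: Kinetic α′-deprotonation (C8 is the only enolisable carbon because C10 is quaternary) and Mannich alkylation anti to the C9 arm; the C8 centre becomes sp2 in step 9, so its configuration is not critical.

Step 7
Reactants: 10 (4S,5S,6R)-5-[(tert-butyldiphenylsilyloxy)methyl]-4-(dimethoxymethyl)-6-[(dimethylamino)methyl]-4-methylcyclohex-2-en-1-one
Product: 11 (1S,4S,5S,6R)-5-[(tert-butyldiphenylsilyloxy)methyl]-4-(dimethoxymethyl)-6-[(dimethylamino)methyl]-4-methylcyclohex-2-en-1-ol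
Conditions: NaBH4, CeCl3·7H2O, MeOH, −78 °C
Reagents that add atoms: none
Why: Luche 1,2-reduction; axial hydride delivery on the α face of the half-chair with equatorial C8 and C9 arms should give the pseudo-equatorial β-alcohol at C7, cis to the C9 arm and the C10 methyl.

Step 8
Reactants: 11 (1S,4S,5S,6R)-5-[(tert-butyldiphenylsilyloxy)methyl]-4-(dimethoxymethyl)-6-[(dimethylamino)methyl]-4-methylcyclohex-2-en-1-ol; 12 2-methoxypropene
Product: 17 (4aS,5S,6R,8aR)-5-[(tert-butyldiphenylsilyloxy)methyl]-6-[(dimethylamino)methyl]-4a-methyl-4a,5,6,8a-tetrahydronaphthalen-2(1H)-one, via isopropenyl ether 13 (not isolated), via methyl ketone 14 (not isolated), via keto aldehyde 15 (not isolated), via aldol 16 (not isolated)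
Conditions: 12 (10 equiv), EtCO2H (1.3 equiv), o-xylene, 150 °C, sealed tube; then vent, 2 M HCl(aq), THF, 50 °C
Reagents that add atoms: none
Why: Acid-catalysed exchange puts the isopropenyl group of 12 on the C7 oxygen (13), and a Saucy–Marbet variant of the Claisen rearrangement, a suprafacial [3,3] shift with C7–O pseudoaxial, moves its CH2 terminus to C5 on the β face; this forms C4–C5 and turns C7–O into the C6=C7 alkene and the C3 ketone (14). Aqueous acid then frees the neopentyl aldehyde (15), and the methyl ketone enol adds to it (16) and water is lost, forming C1–C2; the closest known reactions are the isopropenyl ether Claisen rearrangement of cyclohexenols and the acid-mediated aldol cyclisation of 1,5-keto aldehydes. Ring A closes by a 6-(enolendo)-exo-trig aldol addition. The new stereocentre C5 is set by 1,3-chirality transfer from C7 (β-oxygen gives β-carbon), and because C1 is α on C10 the ring fusion must be trans. The step needs closure through the ketone methyl only, which is secured because attack by the C4 methylene would give a cyclobutane and the aldehyde has no α-hydrogen; the symmetric acetone unit removes any regiochemical question in the enol ether.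

Step 9
Reactants: 17 (4aS,5S,6R,8aR)-5-[(tert-butyldiphenylsilyloxy)methyl]-6-[(dimethylamino)methyl]-4a-methyl-4a,5,6,8a-tetrahydronaphthalen-2(1H)-one
Product: 20 (4aS,5S,8aR)-5-[(tert-butyldiphenylsilyloxy)methyl]-1,1,4a-trimethyl-6-methylidene-4a,5,6,8a-tetrahydronaphthalen-2(1H)-one, via ammonium iodide 18 (not isolated), via dimethylated ammonium iodide 19 (not isolated)
Conditions: MeI (1.2 equiv), THF, rt; then KOt-Bu (5 equiv), MeI (4 equiv), t-BuOH/THF, 0 → 45 °C
Reagents that add atoms: iodomethane CI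
Why: Menshutkin N-methylation, exhaustive α′-methylation of the cross-conjugated enolate (C4 is the only enolisable carbon because C2 is vinylic and C10 quaternary) and Hofmann elimination of the allylic C8 hydrogen with loss of trimethylamine should install the gem-dimethyl group and the exocyclic C8=C12 alkene.

Step 10
Reactants: 20 (4aS,5S,8aR)-5-[(tert-butyldiphenylsilyloxy)methyl]-1,1,4a-trimethyl-6-methylidene-4a,5,6,8a-tetrahydronaphthalen-2(1H)-one
Product: 21 (4aS,5S,8aR)-5-[(tert-butyldiphenylsilyloxy)methyl]-1,1,4a-trimethyl-6-methylidene-3,4,4a,5,6,8a-hexahydronaphthalen-2(1H)-one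
Conditions: Cu(OAc)2 (5 mol%), 1,2-bis(diphenylphosphino)benzene (5 mol%), (EtO)2MeSiH, t-BuOH, toluene, 0 °C → rt
Reagents that add atoms: none
Why: Phosphine-ligated CuH conjugate reduction of the enone; the unactivated s-trans diene and the hindered ketone should not react under these conditions.

Step 11
Reactants: 21 (4aS,5S,8aR)-5-[(tert-butyldiphenylsilyloxy)methyl]-1,1,4a-trimethyl-6-methylidene-3,4,4a,5,6,8a-hexahydronaphthalen-2(1H)-one
Product: 22 (2R,4aS,5S,8aR)-5-[(tert-butyldiphenylsilyloxy)methyl]-1,1,4a-trimethyl-6-methylidene-1,2,3,4,4a,5,6,8a-octahydronaphthalen-2-ol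
Conditions: LiBH(s-Bu)3, THF, −78 °C; then NaOH, H2O2, 0 °C
Reagents that add atoms: none
Why: Bulky trialkylborohydride reduction; attack along the equatorial trajectory avoids the axial hydrogens at C1 and C5 on the α face and should give the axial 3α-alcohol.

Step 12
Reactants: 22 (2R,4aS,5S,8aR)-5-[(tert-butyldiphenylsilyloxy)methyl]-1,1,4a-trimethyl-6-methylidene-1,2,3,4,4a,5,6,8a-octahydronaphthalen-2-ol
Product: 23 (2R,4aS,5S,8aR)-5-(hydroxymethyl)-1,1,4a-trimethyl-6-methylidene-1,2,3,4,4a,5,6,8a-octahydronaphthalen-2-ol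
Conditions: Bu4NF, THF, rt
Reagents that add atoms: none
Why: Fluoride-induced cleavage of the silyl ether, which leaves the diene and the secondary alcohol untouched.

Step 13
Reactants: 23 (2R,4aS,5S,8aR)-5-(hydroxymethyl)-1,1,4a-trimethyl-6-methylidene-1,2,3,4,4a,5,6,8a-octahydronaphthalen-2-ol; 24 umbelliferone (7-hydroxy-2H-chromen-2-one)
Product: 25 7-{[(1S,4aR,6R,8aS)-6-hydroxy-5,5,8a-trimethyl-2-methylidene-1,2,4a,5,6,7,8,8a-octahydronaphthalen-1-yl]methoxy}-2H-chromen-2-one
Conditions: PPh3, i-PrO2CN=NCO2i-Pr, THF, 0 °C → rt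
Reagents that add atoms: none
Why: Mitsunobu etherification; the acidic phenol should displace the primary C11 alkoxyphosphonium, while the axial C3 hydroxyl next to the gem-dimethyl carbon is too hindered to be activated, and no stereocentre is touched.

**Compound list**
1 | 2-(tert-butyldiphenylsilyloxy)acetaldehyde | O=CCO[Si](c1ccccc1)(c1ccccc1)C(C)(C)C | starting material
2 | 2-(triphenylphosphoranylidene)propanal | CC(C=O)=P(c1ccccc1)(c1ccccc1)c1ccccc1 | starting material
3 | (E)-4-(tert-butyldiphenylsilyloxy)-2-methylbut-2-enal | O=C/C(C)=C/CO[Si](c1ccccc1)(c1ccccc1)C(C)(C)C | intermediate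
4 | but-3-en-2-one | CC(=O)C=C | starting material
5 | 2-(triisopropylsilyloxy)buta-1,3-diene | C=CC(=C)O[Si](C(C)C)(C(C)C)C(C)C | intermediate
6 | (1S,6S)-6-[(tert-butyldiphenylsilyloxy)methyl]-1-methyl-4-(triisopropylsilyloxy)cyclohex-3-ene-1-carbaldehyde | O=C[C@@]1(C)CC=C(O[Si](C(C)C)(C(C)C)C(C)C)C[C@@H]1CO[Si](c1ccccc1)(c1ccccc1)C(C)(C)C | intermediate
7 | (1S,6S)-6-[(tert-butyldiphenylsilyloxy)methyl]-1-methyl-4-oxocyclohex-2-ene-1-carbaldehyde | O=C[C@@]1(C)C=CC(=O)C[C@@H]1CO[Si](c1ccccc1)(c1ccccc1)C(C)(C)C | intermediate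
8 | (4S,5S)-5-[(tert-butyldiphenylsilyloxy)methyl]-4-(dimethoxymethyl)-4-methylcyclohex-2-en-1-one | COC(OC)[C@@]1(C)C=CC(=O)C[C@@H]1CO[Si](c1ccccc1)(c1ccccc1)C(C)(C)C | intermediate
9 | lithium dienolate of 8 (O–Li on C7, C7=C8) | COC(OC)[C@@]1(C)C=CC(O[Li])=C[C@@H]1CO[Si](c1ccccc1)(c1ccccc1)C(C)(C)C | intermediate
10 | (4S,5S,6R)-5-[(tert-butyldiphenylsilyloxy)methyl]-4-(dimethoxymethyl)-6-[(dimethylamino)methyl]-4-methylcyclohex-2-en-1-one | COC(OC)[C@@]1(C)C=CC(=O)[C@@H](CN(C)C)[C@@H]1CO[Si](c1ccccc1)(c1ccccc1)C(C)(C)C | intermediate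
11 | (1S,4S,5S,6R)-5-[(tert-butyldiphenylsilyloxy)methyl]-4-(dimethoxymethyl)-6-[(dimethylamino)methyl]-4-methylcyclohex-2-en-1-ol | COC(OC)[C@@]1(C)C=C[C@H](O)[C@@H](CN(C)C)[C@@H]1CO[Si](c1ccccc1)(c1ccccc1)C(C)(C)C | intermediate
12 | 2-methoxypropene | COC(C)=C | starting material
13 | prop-1-en-2-yl ether of 11 at the C7 oxygen (all centres as in 11) | COC(OC)[C@@]1(C)C=C[C@H](OC(C)=C)[C@@H](CN(C)C)[C@@H]1CO[Si](c1ccccc1)(c1ccccc1)C(C)(C)C | intermediate
14 | 1-[(1R,4R,5S,6S)-5-[(tert-butyldiphenylsilyloxy)methyl]-6-(dimethoxymethyl)-4-[(dimethylamino)methyl]-6-methylcyclohex-2-en-1-yl]propan-2-one | COC(OC)[C@@]1(C)[C@H](CC(C)=O)C=C[C@@H](CN(C)C)[C@@H]1CO[Si](c1ccccc1)(c1ccccc1)C(C)(C)C | intermediate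
15 | (1S,2R,5R,6S)-6-[(tert-butyldiphenylsilyloxy)methyl]-5-[(dimethylamino)methyl]-1-methyl-2-(2-oxopropyl)cyclohex-3-ene-1-carbaldehyde | O=C[C@@]1(C)[C@H](CC(C)=O)C=C[C@@H](CN(C)C)[C@@H]1CO[Si](c1ccccc1)(c1ccccc1)C(C)(C)C | intermediate
16 | (4aS,5S,6R,8aR)-5-[(tert-butyldiphenylsilyloxy)methyl]-6-[(dimethylamino)methyl]-4-hydroxy-4a-methyl-3,4,4a,5,6,8a-hexahydronaphthalen-2(1H)-one, both C4 epimers | CN(C)C[C@@H]1C=C[C@H]2CC(=O)CC(O)[C@]2(C)[C@H]1CO[Si](c1ccccc1)(c1ccccc1)C(C)(C)C | intermediate
17 | (4aS,5S,6R,8aR)-5-[(tert-butyldiphenylsilyloxy)methyl]-6-[(dimethylamino)methyl]-4a-methyl-4a,5,6,8a-tetrahydronaphthalen-2(1H)-one | CN(C)C[C@@H]1C=C[C@H]2CC(=O)C=C[C@]2(C)[C@H]1CO[Si](c1ccccc1)(c1ccccc1)C(C)(C)C | intermediate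
18 | N,N,N-trimethylammonium iodide of 17 | C[N+](C)(C)C[C@@H]1C=C[C@H]2CC(=O)C=C[C@]2(C)[C@H]1CO[Si](c1ccccc1)(c1ccccc1)C(C)(C)C.[I-] | intermediate
19 | 1,1-dimethyl derivative of 18 (gem-dimethyl on C4 in drimane numbering) | C[N+](C)(C)C[C@@H]1C=C[C@H]2C(C)(C)C(=O)C=C[C@]2(C)[C@H]1CO[Si](c1ccccc1)(c1ccccc1)C(C)(C)C.[I-] | intermediate
20 | (4aS,5S,8aR)-5-[(tert-butyldiphenylsilyloxy)methyl]-1,1,4a-trimethyl-6-methylidene-4a,5,6,8a-tetrahydronaphthalen-2(1H)-one | C=C1C=C[C@H]2C(C)(C)C(=O)C=C[C@]2(C)[C@H]1CO[Si](c1ccccc1)(c1ccccc1)C(C)(C)C | intermediate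
21 | (4aS,5S,8aR)-5-[(tert-butyldiphenylsilyloxy)methyl]-1,1,4a-trimethyl-6-methylidene-3,4,4a,5,6,8a-hexahydronaphthalen-2(1H)-one | C=C1C=C[C@H]2C(C)(C)C(=O)CC[C@]2(C)[C@H]1CO[Si](c1ccccc1)(c1ccccc1)C(C)(C)C | intermediate
22 | (2R,4aS,5S,8aR)-5-[(tert-butyldiphenylsilyloxy)methyl]-1,1,4a-trimethyl-6-methylidene-1,2,3,4,4a,5,6,8a-octahydronaphthalen-2-ol | C=C1C=C[C@H]2C(C)(C)[C@H](O)CC[C@]2(C)[C@H]1CO[Si](c1ccccc1)(c1ccccc1)C(C)(C)C | intermediate
23 | (2R,4aS,5S,8aR)-5-(hydroxymethyl)-1,1,4a-trimethyl-6-methylidene-1,2,3,4,4a,5,6,8a-octahydronaphthalen-2-ol | C=C1C=C[C@H]2C(C)(C)[C@H](O)CC[C@]2(C)[C@H]1CO | intermediate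
24 | umbelliferone (7-hydroxy-2H-chromen-2-one) | O=c1ccc2ccc(O)cc2o1 | starting material
25 | 7-{[(1S,4aR,6R,8aS)-6-hydroxy-5,5,8a-trimethyl-2-methylidene-1,2,4a,5,6,7,8,8a-octahydronaphthalen-1-yl]methoxy}-2H-chromen-2-one | C=C1C=C[C@H]2C(C)(C)[C@H](O)CC[C@]2(C)[C@H]1COc1ccc2ccc(=O)oc2c1 | target

**Step count**
Total: 13 steps. Longest linear sequence: 12 steps (step 1, then steps 3–13); step 2 is a one-step branch.

**Steps most likely to fail**

Step 8. The acid needed for the enol ether exchange may instead ionise the allylic C7–O bond or promote addition of the enol ether to the acetal, and the [3,3] shift may be slow because C7–O must become pseudoaxial against two 1,3-diaxial contacts. The fallback separates the events and keeps the rearrangement neutral. From 11, acetylation (Ac2O, 4-dimethylaminopyridine, Et3N) would give (1S,4S,5S,6R)-5-[(tert-butyldiphenylsilyloxy)methyl]-4-(dimethoxymethyl)-6-[(dimethylamino)methyl]-4-methylcyclohex-2-en-1-yl acetate F1. Methylenation of the ester carbonyl with Cp2TiMe2 in toluene at 65 °C would give the isopropenyl ether 13, now isolated. Heating 13 in o-xylene at 170–190 °C without acid should effect the Claisen shift to 14, and 2 M aqueous HCl in THF would then take 14 through 15 and 16 to 17, where the route is rejoined.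

Step 9. The second C-methylation at the hindered C4 may stall or be diverted to O-methylation, and the Hofmann elimination may be slow or followed by base-induced migration of the new diene. The fallback replaces the Hofmann elimination by a Cope elimination and methylates stepwise. From 17, 3-chloroperbenzoic acid (1 equiv, CH2Cl2, −20 °C) would give the amine N-oxide of 17 F2, which on warming in THF should lose N,N-dimethylhydroxylamine to give (4aS,5S,8aR)-5-[(tert-butyldiphenylsilyloxy)methyl]-4a-methyl-6-methylidene-4a,5,6,8a-tetrahydronaphthalen-2(1H)-one F3. Kinetic enolate methylation (LiN(i-Pr)2, MeI, THF, −78 °C) would give the 1-methyl derivative of F3 F4, and a second round would give 20, where the route is rejoined.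

Step 3. The trisubstituted enal is a weak dienophile, so the catalysed cycloaddition may be sluggish and facial selectivity may erode. The fallback gives up asymmetric catalysis for a racemic cycloaddition and a physical separation. From 3, uncatalysed cycloaddition with commercial (E)-3-(tert-butyldimethylsilyloxy)-N,N-dimethylbuta-1,3-dien-1-amine in toluene at 40–80 °C would give racemic 2-(dimethylamino)-6-[(tert-butyldiphenylsilyloxy)methyl]-1-methyl-4-(tert-butyldimethylsilyloxy)cyclohex-3-ene-1-carbaldehyde F5. Dilute HCl in THF would hydrolyse the enol ether and eliminate dimethylamine to give racemic 7, that is 7 together with its mirror image, the (1R,6R)-enantiomer of 7 F6. Preparative chromatography on a chiral stationary phase would separate them, and the route is rejoined at 7; steps 2 and 4 are then not needed.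

**Further compounds**
F1 | step 8 | (1S,4S,5S,6R)-5-[(tert-butyldiphenylsilyloxy)methyl]-4-(dimethoxymethyl)-6-[(dimethylamino)methyl]-4-methylcyclohex-2-en-1-yl acetate | COC(OC)[C@@]1(C)C=C[C@H](OC(C)=O)[C@@H](CN(C)C)[C@@H]1CO[Si](c1ccccc1)(c1ccccc1)C(C)(C)C
F2 | step 9 | amine N-oxide of 17 | C[N+](C)([O-])C[C@@H]1C=C[C@H]2CC(=O)C=C[C@]2(C)[C@H]1CO[Si](c1ccccc1)(c1ccccc1)C(C)(C)C
F3 | step 9 | (4aS,5S,8aR)-5-[(tert-butyldiphenylsilyloxy)methyl]-4a-methyl-6-methylidene-4a,5,6,8a-tetrahydronaphthalen-2(1H)-one | C=C1C=C[C@H]2CC(=O)C=C[C@]2(C)[C@H]1CO[Si](c1ccccc1)(c1ccccc1)C(C)(C)C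
F4 | step 9 | 1-methyl derivative of F3, both C1 epimers | C=C1C=C[C@H]2C(C)C(=O)C=C[C@]2(C)[C@H]1CO[Si](c1ccccc1)(c1ccccc1)C(C)(C)C
F5 | step 3 | racemic 2-(dimethylamino)-6-[(tert-butyldiphenylsilyloxy)methyl]-1-methyl-4-(tert-butyldimethylsilyloxy)cyclohex-3-ene-1-carbaldehyde, drawn as the enantiomer that leads to 7, amine-bearing carbon undefined | O=C[C@@]1(C)C(N(C)C)C=C(O[Si](C)(C)C(C)(C)C)C[C@@H]1CO[Si](c1ccccc1)(c1ccccc1)C(C)(C)C
F6 | step 3 | (1R,6R)-6-[(tert-butyldiphenylsilyloxy)methyl]-1-methyl-4-oxocyclohex-2-ene-1-carbaldehyde | O=C[C@]1(C)C=CC(=O)C[C@H]1CO[Si](c1ccccc1)(c1ccccc1)C(C)(C)C
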